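**Assumption:** the target SMILES contains no stereocentres (Kanzonol L is achiral), so there is no enantiomer to control. The only stereo-elements in the route are the E-alkene of 11 and the racemic trans-epoxide 13; both are erased by step 9.

## Retrosynthetic overview

1. The usual C3–aryl disconnections (Suzuki on a 3-iodochromone, or a Friedel–Crafts deoxybenzoin) are deliberately not used; the 4-pyranone C ring is closed last from o-MOM-oxy β-keto-aldehyde 14.
2. Key step: 14 comes from chalcone epoxide 13 by a Lewis-acid 1,2-aroyl shift (House–Meinwald rearrangement), which forms the C3–C4 bond with both prenyls and the chromene already in place.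
3. 13 comes from chalcone 11 by nucleophilic (Weitz–Scheffer) epoxidation, which leaves the three electron-rich alkenes untouched; 11 is a Claisen–Schmidt union of ketone 5 and aldehyde 10.
4. 5 comes from 2,4,6-trihydroxyacetophenone by direct C-diprenylation; 10 comes from 2,4-dihydroxybenzaldehyde by a propargyl-ether Claisen/oxa-6π sequence.
5. Ring order: A and B benzene rings are purchased; dimethylpyran ring (step 5), then transient oxirane (step 7), then 4-pyranone C ring (step 9).

## Route

**Step 1**
Reactants: 1, 2,4,6-trihydroxyacetophenone; 2, prenyl bromide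
Product: 3, 1-[2,4,6-trihydroxy-3,5-bis(3-methylbut-2-en-1-yl)phenyl]ethan-1-one
Conditions: 2 (2.2 equiv), 10% aq. KOH, 0 °C → rt, 3 h
Reagents that add atoms: prenyl bromide (2), CC(C)=CCBr
Why: C-alkylation of the ambident acylphloroglucinolate by a soft allylic bromide in water, where the oxygens are hydrogen-bond-solvated, puts a prenyl on each of the two equivalent free ring carbons; this is a known but modest-yielding reaction (about 30% expected, separated from mono- and over-alkylated material).

**Step 2**
Reactants: 3; 4, chloromethyl methyl ether (MOMCl)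
Product: 5, 1-[2,4,6-tris(methoxymethoxy)-3,5-bis(3-methylbut-2-en-1-yl)phenyl]ethan-1-one
Conditions: NaH (3.3 equiv), MOMCl (3.6 equiv), DMF, 0 °C → rt
Reagents that add atoms: MOMCl (4), COCCl
Why: Williamson O-alkylation of all three phenoxides (including the chelated one) with a hard electrophile; masking the ortho-OH prevents Algar–Flynn–Oyamada cyclisation in step 7 and makes the ketone stable to the aldol base.

**Step 3**
Reactants: 6, 2,4-dihydroxybenzaldehyde; 4, MOMCl
Product: 7, 2-hydroxy-4-(methoxymethoxy)benzaldehyde
Conditions: MOMCl (1.1 equiv), K2CO3, acetone, rt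
Reagents that add atoms: MOMCl (4), COCCl
Why: Regioselective O-alkylation: the 2-OH is hydrogen-bonded to the aldehyde and poorly nucleophilic, so the more acidic, unhindered 4-OH reacts.

**Step 4**
Reactants: 7; 8, 3-chloro-3-methylbut-1-yne
Product: 9, 4-(methoxymethoxy)-2-[(2-methylbut-3-yn-2-yl)oxy]benzaldehyde
Conditions: 8 (2 equiv), DBU, CuCl2·2H2O (1 mol %), MeCN, 0 °C → rt
Reagents that add atoms: 3-chloro-3-methylbut-1-yne (8), CC(C)(Cl)C#C
Why: Copper-catalysed propargylic substitution (via a Cu-acetylide/allenylidene electrophile) is the standard way to make hindered aryl 1,1-dimethylpropargyl ethers and tolerates the aldehyde and MOM ether.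

**Step 5**
Reactants: 9
Product: 10, 5-(methoxymethoxy)-2,2-dimethyl-2H-chromene-8-carbaldehyde
Conditions: PhNEt2, 180 °C, 2 h, Ar
Reagents that add atoms: none
Why: Aromatic propargyl Claisen rearrangement, then 1,5-H shift and oxa-6π electrocyclisation (thermal chromene synthesis); the only free ortho carbon is C3, because the other ortho position carries CHO, so the pyran is fused with its oxygen next to the future isoflavone attachment carbon.

**Step 6**
Reactants: 5; 10
Product: 11, (E)-3-[5-(methoxymethoxy)-2,2-dimethyl-2H-chromen-8-yl]-1-[2,4,6-tris(methoxymethoxy)-3,5-bis(3-methylbut-2-en-1-yl)phenyl]prop-2-en-1-one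
Conditions: KOH (50% aq.), EtOH, rt, 36 h
Reagents that add atoms: none (both partners are the numbered reactants; water is lost)
Why: Claisen–Schmidt aldol condensation of a methyl ketone with a non-enolisable aldehyde; E1cB dehydration gives the thermodynamic E-enone, and MOM ethers, prenyls and the chromene are base-stable.

**Step 7**
Reactants: 11; 12, hydrogen peroxide
Product: 13, rac-trans epoxy ketone: [(2R*,3S*)-3-[5-(methoxymethoxy)-2,2-dimethyl-2H-chromen-8-yl]oxiran-2-yl][2,4,6-tris(methoxymethoxy)-3,5-bis(3-methylbut-2-en-1-yl)phenyl]methanone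
Conditions: 30% H2O2, 2 M NaOH, MeOH–THF, 0 °C → rt; purify on Et3N-deactivated silica
Reagents that add atoms: hydrogen peroxide (12), OO
Why: Weitz–Scheffer nucleophilic epoxidation: hydroperoxide adds only to the electron-poor enone, so the two prenyl alkenes and the chromene alkene are untouched; the stepwise mechanism gives the trans-epoxide as a racemate, which is irrelevant because both centres are destroyed in steps 8–9.

**Step 8 (key step)**
Reactants: 13
Product: 14, 2-[5-(methoxymethoxy)-2,2-dimethyl-2H-chromen-8-yl]-3-oxo-3-[2,4,6-tris(methoxymethoxy)-3,5-bis(3-methylbut-2-en-1-yl)phenyl]propanal (racemic, largely enolised)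
Conditions: BF3·OEt2 (0.5 equiv), CH2Cl2, −40 → −20 °C, 15 min; Et3N quench
Reagents that add atoms: none
Why: House–Meinwald rearrangement of an α,β-epoxy ketone: the Lewis acid opens the Cβ–O bond regiospecifically to a benzylic cation stabilised by the ortho- and para-oxygens of the B ring, and the neighbouring aroyl group undergoes a 1,2-shift in preference to hydride, which forms the future C3–C4 bond and leaves the old Cα as the aldehyde (the future C2); this is the known chalcone-epoxide route to isoflavones, run cold, briefly and aprotically to spare the prenyls, chromene and MOM ethers.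

**Step 9**
Reactants: 14
Product: 15, Kanzonol L, 5,7-dihydroxy-3-(5-hydroxy-2,2-dimethyl-2H-chromen-8-yl)-6,8-bis(3-methylbut-2-en-1-yl)-4H-chromen-4-one
Conditions: 3 M aq. HCl, MeOH–THF, 45 °C, 1–2 h
Reagents that add atoms: none
Why: Acetal hydrolysis removes all four MOM groups, and a freed ortho-phenol adds to the aldehyde to give a 2-hydroxyisoflavanone that dehydrates to the 4-pyranone; the two ortho oxygens of the A ring are equivalent, so only one isoflavone can form, and dilute HCl/MeOH is the usual MOM removal for prenylated and pyrano-flavonoids.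

## Compound list

1 | 2,4,6-trihydroxyacetophenone | CC(=O)c1c(O)cc(O)cc1O | starting material
2 | prenyl bromide (1-bromo-3-methylbut-2-ene) | CC(C)=CCBr | starting material
3 | 1-[2,4,6-trihydroxy-3,5-bis(3-methylbut-2-en-1-yl)phenyl]ethan-1-one | CC(=O)c1c(O)c(CC=C(C)C)c(O)c(CC=C(C)C)c1O | intermediate
4 | chloromethyl methyl ether (MOMCl) | COCCl | starting material
5 | 1-[2,4,6-tris(methoxymethoxy)-3,5-bis(3-methylbut-2-en-1-yl)phenyl]ethan-1-one | CC(=O)c1c(OCOC)c(CC=C(C)C)c(OCOC)c(CC=C(C)C)c1OCOC | intermediate
6 | 2,4-dihydroxybenzaldehyde | O=Cc1ccc(O)cc1O | starting material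
7 | 2-hydroxy-4-(methoxymethoxy)benzaldehyde | O=Cc1ccc(OCOC)cc1O | intermediate
8 | 3-chloro-3-methylbut-1-yne | CC(C)(Cl)C#C | starting material
9 | 4-(methoxymethoxy)-2-[(2-methylbut-3-yn-2-yl)oxy]benzaldehyde | O=Cc1ccc(OCOC)cc1OC(C)(C)C#C | intermediate
10 | 5-(methoxymethoxy)-2,2-dimethyl-2H-chromene-8-carbaldehyde | O=Cc1ccc(OCOC)c2C=CC(C)(C)Oc12 | intermediate
11 | (E)-chalcone from 5 + 10 | CC(C)=CCc1c(OCOC)c(CC=C(C)C)c(OCOC)c(C(=O)/C=C/c2ccc(OCOC)c3C=CC(C)(C)Oc23)c1OCOC | intermediate
12 | hydrogen peroxide | OO | starting material
13 | rac-trans-(2R*,3S*) chalcone epoxide (one enantiomer drawn) | CC(C)=CCc1c(OCOC)c(CC=C(C)C)c(OCOC)c(C(=O)[C@@H]2O[C@H]2c2ccc(OCOC)c3C=CC(C)(C)Oc23)c1OCOC | intermediate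
14 | 2-aryl-3-oxo-3-arylpropanal (α-formyl deoxybenzoin, racemic/enolised) | CC(C)=CCc1c(OCOC)c(CC=C(C)C)c(OCOC)c(C(=O)C(C=O)c2ccc(OCOC)c3C=CC(C)(C)Oc23)c1OCOC | intermediate
15 | Kanzonol L | CC(C)=CCc1c(O)c(CC=C(C)C)c2occ(-c3ccc(O)c4c3OC(C)(C)C=C4)c(=O)c2c1O | target

## Summary

**Total steps:** 9.
**Longest linear sequence:** 7 (6 → 7 → 9 → 10 → 11 → 13 → 14 → 15; the A-ring branch 1 → 3 → 5 is 2 steps before the union).

**Three steps most likely to fail, with fallbacks:**

- **Step 8 (1,2-aroyl shift).** Risks are BF3 attack on the prenyl or chromene alkenes or MOM ethers, capture of the cation by an ortho-MOM oxygen (giving a dihydroflavonol), or hydride shift. Fallback: abandon the rearrangement and make the C3–aryl bond by Pd-catalysed α-arylation of ketone 5 with 8-bromo-5-(methoxymethoxy)-2,2-dimethyl-2H-chromene (from 4-bromoresorcinol by mono-MOM protection, the same propargylation and the same Claisen step). Then insert C2 with DMF-DMA and close and deprotect with acid.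
- **Step 9 (global acid deprotection and ring closure).** Risks are acid-catalysed cyclisation of the o-prenylphenols to chromans or hydration of the chromene. Fallback: change the protecting-group class to fluoride-labile SEM ethers (SEMCl in steps 2 and 3) and unmask with TBAF, so no Brønsted acid is used; the free o-hydroxy β-keto-aldehyde cyclises spontaneously or with a trace of AcOH.
- **Step 1 (direct C-diprenylation).** Risks are low yield and mono-, gem- and O-alkylated by-products. Fallback: O-allylate 1 to 2-hydroxy-4,6-bis(allyloxy)acetophenone, run a double aromatic Claisen rearrangement (about 190 °C) to the 3,5-diallyl triol, protect as the tris-MOM ether, and convert both allyls to prenyls by cross-metathesis with 2-methyl-2-butene (Grubbs II) to reach 5.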